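The readings were computed for an exercise; the scatter is artificial.

**Choice.** We choose to reckon this flask's substrate in powers of ten, on a log scale, and to read the target from the curve it shares with the earlier runs.

| setting | Friday's | Tuesday's | flask |
|---|---|---|---|
| substrate | 12 mM | 48 mM | 24 mM |
| capture agent | 1.2 mM | 1.2 mM | 1.20 mM |
| remark | run made earlier | run made earlier |  |
| time |  |  | 6.0 d |

| run | time / d | target / % | substrate / % |
|---|---|---|---|
| Friday's | 1.04 | 18.6 | 44.4 |
| Friday's | 2.08 | 41.9 | 23.6 |
| Friday's | 3.00 | 57.0 | 13.7 |
| Friday's | 4.00 | 67.0 | 8.1 |
| Friday's | 5.00 | 72.4 | 2.9 |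
| Tuesday's | 0.417 | 5.7 | 68.0 |
| Tuesday's | 0.833 | 13.8 | 51.7 |
| Tuesday's | 1.25 | 24.7 | 38.8 |
| Tuesday's | 2.50 | 49.0 | 16.7 |
| Tuesday's | 5.00 | 73.4 | 3.6 |

(readings scatter by 1 percentage point)

- amount of target in the flask at 6.0 d, in percent of the substrate charged
- amount of substrate in the flask at 6.0 d, in percent of the substrate charged

**Charge.** Tuesday's run holds 4.00 times the substrate of Friday's run, yet at 5.00 d their substrate readings differ by 0.7 percentage points, with a scatter of 1 point. The asked flask, at 24 mM, lies between the two charges, so we place it on the same percentage curve.

**Turned round.** Tuesday's run falls from 51.7% at 0.833 d to 3.6% at 5.00 d, which gives 3.60 d. This is the decade time, the days the substrate needs to fall by one power of ten. For the opposite outcome, with the substrate not yet one power of ten below its charge at 6.0 d, a straight line on the log scale from the charge needs a decade time of at least 6.0 d. The readings show a decade time shorter than that by a factor of 1.67.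

**Our reckoning.** Carrying Tuesday's last reading forward to 6.0 d, we expect 1.90% substrate. In Friday's and Tuesday's runs the target is still climbing, through 72.4% and 73.4% at 5.00 d.

**Forecast.** The forecast, reading the substrate as “nearly first-order, with the same percentage curve”, gives 77% target and 1.8% substrate.

**Result.** The flask gives 76.7% target and 2.23% substrate.

    substrate ⇌ intermediate A (K = 0.108, k = 0.0117 /h)
    intermediate A ⇌ intermediate B (K = 0.585, k = 0.00686 /h)
    substrate → intermediate C (k = 0.0292 /h)
    intermediate C ⇌ intermediate D (K = 0.230, k = 0.0312 /h)
    intermediate C → target (k = 0.0460 /h)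
    intermediate C → side product (k = 0.00837 /h)
    capture agent + intermediate D → trapped intermediate (k = 9.99 /M/h)

**Decade time again.** From 13.0% at 3.00 d to 2.23% at 6.0 d, this flask's substrate has a decade time of 3.92 d, longer than 3.60 d. For a neighbour flask of the same charges, read at 40 h, the carried decade time, counted from Tuesday's reading at 0.833 d, gives 30.3% substrate, and that flask holds 29.9%. Target in this flask stands short of the charge at 6.0 d mainly because of the step from intermediate C to side product: the run with that step taken away gives 89.3% target, against 76.7% in this flask.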